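**Plan**

- Retrosynthesis: the two benzyl ethers come off last and the butanoyl C–C bond at C5' of ring B is cut. Ring B is then opened at C1'–C6' and C3'–C4'. This removes C4'–C5'–C6' as a malonyl unit and leaves C1' (with the CH2 bridge), C2' (O) and C3' (with its methyl) as the α-carbon, carbonyl and α'-carbon of 1-(ring A)pentan-3-one.
- That ketone, as its enol ether, goes back to an enone, which is cut at the C=C next to ring A into a ring A aldehyde and a ketophosphonate. Ring A goes back to 2-methylphloroglucinol by removing formyl, benzyl, O-methyl and pentanoyl groups.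
- Forward: ring A is bought as an aromatic ring and dressed in four steps. The five-carbon chain is joined by olefination, 1,4-hydrosilylation gives the enol ether, and ring B is built on that chain in one operation. Butanoylation and hydrogenolysis finish.
- Stereochemistry: the target has no stereocentre. The E enone and Z enol ether geometries come from the olefination and from the s-cis 1,4-addition, and both vanish when ring B aromatises.

Key step: step 7

Remark: intermediates 11 and 12 carry transient, undefined stereocentres that disappear on aromatisation, so their SMILES carry no descriptors.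

**Route**

Step 1
Reactants: 1 2-methylphloroglucinol; 2 pentanoyl chloride
Product: 3 1-(2,4,6-trihydroxy-3-methylphenyl)pentan-1-one
Conditions: AlCl3 (3.5 equiv), PhNO2/CS2, 0 °C → 50 °C; ice, aq HCl
Reagents that add atoms: none
Why: Friedel–Crafts acylation of a phloroglucinol; the two open ring positions of 1 are equivalent and the first acyl group deactivates the ring against a second.

Step 2
Reactants: 3 1-(2,4,6-trihydroxy-3-methylphenyl)pentan-1-one
Product: 4 1-(2,6-dihydroxy-4-methoxy-3-methylphenyl)pentan-1-one
Conditions: Me2SO4 (1.0 equiv), K2CO3 (1.0 equiv), acetone, rt → 40 °C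
Reagents that add atoms: dimethyl sulfate, COS(=O)(=O)OC
Why: Williamson-type O-methylation; the hydroxyl para to the ketone is the most acidic and is not hydrogen-bonded to the carbonyl, so one equivalent of reagent should take it first, as in the usual preparation of 4-O-methyl phloroacylphenones, and any ortho-methylated isomer is removed at this stage.

Step 3
Reactants: 4 1-(2,6-dihydroxy-4-methoxy-3-methylphenyl)pentan-1-one
Product: 5 2,4-dihydroxy-6-methoxy-5-methyl-3-pentanoylbenzaldehyde
Conditions: POCl3 (1.5 equiv), DMF, EtOAc, 0 °C → rt; then H2O, 60 °C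
Reagents that add atoms: N,N-dimethylformamide, CN(C)C=O; water, O
Why: Vilsmeier–Haack formylation; only one ring position is open, it is activated by the flanking OH and OMe and by the para OH, and at room temperature the ring carbon should react well before the ketone side chain.

Step 4
Reactants: 5 2,4-dihydroxy-6-methoxy-5-methyl-3-pentanoylbenzaldehyde
Product: 6 2,4-bis(benzyloxy)-6-methoxy-5-methyl-3-pentanoylbenzaldehyde
Conditions: BnBr (2.6 equiv), K2CO3 (3 equiv), n-Bu4NI (cat.), DMF, 60 °C
Reagents that add atoms: benzyl bromide, BrCc1ccccc1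
Why: Williamson benzylation of phenoxides in a dipolar aprotic solvent, which favours O- over C-alkylation; both hydroxyls are chelated, hence the warming and the excess of reagent.

Step 5
Reactants: 6 2,4-bis(benzyloxy)-6-methoxy-5-methyl-3-pentanoylbenzaldehyde; 7 diethyl (2-oxobutyl)phosphonate
Product: 8 (E)-1-[2,4-bis(benzyloxy)-6-methoxy-5-methyl-3-pentanoylphenyl]pent-1-en-3-one
Conditions: LiCl, DBU, MeCN, rt → 40 °C
Reagents that add atoms: none
Why: Horner–Wadsworth–Emmons olefination under mild LiCl/amine (Masamune–Roush) conditions; the stabilised ketophosphonate anion reacts with the aldehyde, leaves the hindered aryl ketone alone and gives the E enone.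

Step 6
Reactants: 8 (E)-1-[2,4-bis(benzyloxy)-6-methoxy-5-methyl-3-pentanoylphenyl]pent-1-en-3-one
Product: 9 triethyl{[(Z)-1-[2,4-bis(benzyloxy)-6-methoxy-5-methyl-3-pentanoylphenyl]pent-2-en-3-yl]oxy}silane
Conditions: Et3SiH (1.3 equiv), RhCl(PPh3)3 (2 mol %), THF, 50 °C; filtration through Et3N-treated Florisil, used promptly
Reagents that add atoms: triethylsilane, CC[SiH](CC)CC
Why: 1,4-hydrosilylation of an enone with a monohydrosilane under RhCl(PPh3)3 catalysis; addition across the s-cis enone places CH2Ar and OSiEt3 cis (Z) and fixes the position of the enol ether, while the hindered aryl ketone and the benzyl ethers are not touched.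

Step 7
Reactants: 9 triethyl{[(Z)-1-[2,4-bis(benzyloxy)-6-methoxy-5-methyl-3-pentanoylphenyl]pent-2-en-3-yl]oxy}silane; 10 malonyl dichloride
Product: 13 1-[2,6-bis(benzyloxy)-4-methoxy-3-methyl-5-(2,4,6-trihydroxy-3-methylbenzyl)phenyl]pentan-1-one, via diketo acid chloride 11 (not isolated), via cyclohexane-1,3,5-trione 12 (not isolated)
Conditions: 10 (1.05 equiv), CH2Cl2, −20 °C → rt; then aq KOH, BnEt3NCl, rt, argon; acidified with aq HCl
Reagents that add atoms: none
Why: C1' of the enol ether attacks one acyl chloride of 10 (directly or via chlorocarbonylketene) with loss of the silyl group to give 11, whose ketone re-enolises toward the ethyl side so that C3' can attack the second acyl chloride and give trione 12, which tautomerises at once to the aromatic triol 13. The closest known reaction type is the Effenberger α,α'-annulation of ketone enol ethers with malonyl dichloride, established for cyclic ketones that give bicyclic triones and used here on an acyclic enol ether whose trione can aromatise. Ring B closes as a six-membered carbocycle by a 6-(enolendo)-exo-trig C-acylation. No stereocentre is created, and the Z geometry of 9 and the transient stereocentres of 11 and 12 are erased on aromatisation. The step needs carbon rather than oxygen to close the ring (oxygen closure would give a 4-hydroxy-2-pyrone); low temperature, a single equivalent of 10, a phase-transfer KOH work-up that opens O-acylated material and lets it re-close at carbon, and aromatisation as the thermodynamic sink are meant to secure this. Chemoselectivity comes from the substrate, since ring A is fully substituted and etherified and its aryl ketone sits between two ortho benzyloxy groups, leaving the enol ether as the only nucleophile.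

Step 8
Reactants: 13 1-[2,6-bis(benzyloxy)-4-methoxy-3-methyl-5-(2,4,6-trihydroxy-3-methylbenzyl)phenyl]pentan-1-one; 14 butanoyl chloride
Product: 15 1-[2,6-bis(benzyloxy)-3-(3-butanoyl-2,4,6-trihydroxy-5-methylbenzyl)-4-methoxy-5-methylphenyl]pentan-1-one
Conditions: 14 (1.1 equiv), BF3·OEt2 (3 equiv), CH2Cl2/1,4-dioxane, 0 °C → rt; aq work-up
Reagents that add atoms: none
Why: Friedel–Crafts acylation of a phloroglucinol promoted by BF3·OEt2; C5' is the only unsubstituted ring carbon in the molecule, any phenyl ester formed first can migrate to it (Fries) under the same Lewis acid, and at room temperature this acid should leave the benzyl ethers in place.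

Step 9
Reactants: 15 1-[2,6-bis(benzyloxy)-3-(3-butanoyl-2,4,6-trihydroxy-5-methylbenzyl)-4-methoxy-5-methylphenyl]pentan-1-one
Product: 16 1-[3-(3-butanoyl-2,4,6-trihydroxy-5-methylbenzyl)-2,6-dihydroxy-4-methoxy-5-methylphenyl]pentan-1-one (CNP0228890.0)
Conditions: H2 (1 atm), 10% Pd/C, EtOAc/MeOH, rt
Reagents that add atoms: none
Why: hydrogenolysis of benzyl aryl ethers over Pd/C; the chelated aryl ketones and the diarylmethane should not be reduced under one atmosphere of hydrogen at room temperature.

**Compound list**

1 | 2-methylphloroglucinol (2-methylbenzene-1,3,5-triol) | Cc1c(O)cc(O)cc1O | starting material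
2 | pentanoyl chloride | CCCCC(=O)Cl | starting material
3 | 1-(2,4,6-trihydroxy-3-methylphenyl)pentan-1-one | CCCCC(=O)c1c(O)cc(O)c(C)c1O | intermediate
4 | 1-(2,6-dihydroxy-4-methoxy-3-methylphenyl)pentan-1-one | CCCCC(=O)c1c(O)cc(OC)c(C)c1O | intermediate
5 | 2,4-dihydroxy-6-methoxy-5-methyl-3-pentanoylbenzaldehyde | CCCCC(=O)c1c(O)c(C)c(OC)c(C=O)c1O | intermediate
6 | 2,4-bis(benzyloxy)-6-methoxy-5-methyl-3-pentanoylbenzaldehyde | CCCCC(=O)c1c(OCc2ccccc2)c(C)c(OC)c(C=O)c1OCc1ccccc1 | intermediate
7 | diethyl (2-oxobutyl)phosphonate | CCC(=O)CP(=O)(OCC)OCC | starting material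
8 | (E)-1-[2,4-bis(benzyloxy)-6-methoxy-5-methyl-3-pentanoylphenyl]pent-1-en-3-one | CCCCC(=O)c1c(OCc2ccccc2)c(C)c(OC)c(/C=C/C(=O)CC)c1OCc1ccccc1 | intermediate
9 | triethyl{[(Z)-1-[2,4-bis(benzyloxy)-6-methoxy-5-methyl-3-pentanoylphenyl]pent-2-en-3-yl]oxy}silane | CCCCC(=O)c1c(OCc2ccccc2)c(C)c(OC)c(C/C=C(\O[Si](CC)(CC)CC)CC)c1OCc1ccccc1 | intermediate
10 | malonyl dichloride | O=C(Cl)CC(=O)Cl | starting material
11 | 4-{[2,4-bis(benzyloxy)-6-methoxy-5-methyl-3-pentanoylphenyl]methyl}-3,5-dioxoheptanoyl chloride (transient, racemic) | CCCCC(=O)c1c(OCc2ccccc2)c(C)c(OC)c(CC(C(=O)CC)C(=O)CC(=O)Cl)c1OCc1ccccc1 | intermediate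
12 | 2-{[2,4-bis(benzyloxy)-6-methoxy-5-methyl-3-pentanoylphenyl]methyl}-4-methylcyclohexane-1,3,5-trione (transient, stereoisomer mixture) | CCCCC(=O)c1c(OCc2ccccc2)c(C)c(OC)c(CC2C(=O)CC(=O)C(C)C2=O)c1OCc1ccccc1 | intermediate
13 | 1-[2,6-bis(benzyloxy)-4-methoxy-3-methyl-5-(2,4,6-trihydroxy-3-methylbenzyl)phenyl]pentan-1-one | CCCCC(=O)c1c(OCc2ccccc2)c(C)c(OC)c(Cc2c(O)cc(O)c(C)c2O)c1OCc1ccccc1 | intermediate
14 | butanoyl chloride | CCCC(=O)Cl | starting material
15 | 1-[2,6-bis(benzyloxy)-3-(3-butanoyl-2,4,6-trihydroxy-5-methylbenzyl)-4-methoxy-5-methylphenyl]pentan-1-one | CCCCC(=O)c1c(OCc2ccccc2)c(C)c(OC)c(Cc2c(O)c(C)c(O)c(C(=O)CCC)c2O)c1OCc1ccccc1 | intermediate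
16 | 1-[3-(3-butanoyl-2,4,6-trihydroxy-5-methylbenzyl)-2,6-dihydroxy-4-methoxy-5-methylphenyl]pentan-1-one (CNP0228890.0) | CCCCC(=O)c1c(O)c(C)c(OC)c(Cc2c(O)c(C)c(O)c(C(=O)CCC)c2O)c1O | target

**Totals**

Total step count: 9. Longest linear sequence: 9 steps (1 → 16).

**Steps most likely to fail**

Step 7. The ring closure may go through the enol oxygen of 11 and end in a 4-hydroxy-2-pyrone that no longer opens, or the dichloride may be used up by ketene-type oligomerisation before the second acylation. The fallback builds the bridge onto a ready-made ring B. It sets out from 6. NaBH4 in MeOH/THF at 0 °C should reduce only the aldehyde to give 1-[2,6-bis(benzyloxy)-3-(hydroxymethyl)-4-methoxy-5-methylphenyl]pentan-1-one F1. This alcohol is ionised by catalytic TsOH in MeCN at room temperature in the presence of an excess of 1. The trialkoxybenzyl cation alkylates one of the two equivalent open positions of 1 (Friedel–Crafts benzylation), and the excess of 1 holds back double alkylation. The fallback comes back to the route at 13 and continues with step 8.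

Step 8. The acyl group may stay on a phenolic oxygen without migrating to carbon. The Lewis acid may strip benzyl groups and transfer them to the open C5' position. The acid medium may also promote exchange of the diarylmethane bridge before ring B is deactivated by the acyl group. The fallback sets out from 13 and uses a Houben–Hoesch reaction: butyronitrile, ZnCl2 and dry HCl in Et2O at 0 °C. The nitrile-derived electrophile cannot form esters and no strong Lewis acid is present. The product should leave the medium as the sparingly soluble ketiminium chloride of 15, F2. Warming F2 in water hydrolyses it, and the fallback comes back to the route at 15.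

Step 4. Alkylation of the hydroxyl wedged between the two carbonyl groups may stay incomplete. The phenoxide of the fully substituted ring may be benzylated at carbon with loss of aromaticity, or the aldehyde may undergo base-induced aldol condensation. The fallback changes the order of events and sets out from 4. Benzylation with BnBr and K2CO3 in DMF, where each hydroxyl has only one carbonyl neighbour, gives 1-[2,6-bis(benzyloxy)-4-methoxy-3-methylphenyl]pentan-1-one F3. The single open ring position of F3 is then formylated under Rieche-type conditions that spare benzyl ethers (Cl2CHOMe, AgOSO2CF3, CH2Cl2, −78 °C → 0 °C). The fallback comes back to the route at 6.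

**Further compounds**

F1 | step 7 | 1-[2,6-bis(benzyloxy)-3-(hydroxymethyl)-4-methoxy-5-methylphenyl]pentan-1-one | CCCCC(=O)c1c(OCc2ccccc2)c(C)c(OC)c(CO)c1OCc1ccccc1
F2 | step 8 | 1-{3-[2,4-bis(benzyloxy)-6-methoxy-5-methyl-3-pentanoylbenzyl]-2,4,6-trihydroxy-5-methylphenyl}butan-1-iminium chloride | CCCCC(=O)c1c(OCc2ccccc2)c(C)c(OC)c(Cc2c(O)c(C)c(O)c(C(=[NH2+])CCC)c2O)c1OCc1ccccc1.[Cl-]
F3 | step 4 | 1-[2,6-bis(benzyloxy)-4-methoxy-3-methylphenyl]pentan-1-one | CCCCC(=O)c1c(OCc2ccccc2)cc(OC)c(C)c1OCc1ccccc1
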